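**The leftover.** I began from what the recipes leave over: if the starting material, the limiting reagent, went entirely through the first step, 0.200 of reagent, as a fraction of the charge, would stand over.

| flask | starting material | reagent | remark | time |
|---|---|---|---|---|
| south | 0.059 M | 1.20 equiv | one stirred flow tank at steady state, fed with the mixture as stated, mean residence time 3.0 min |  |
| north-west | 0.059 M | 1.20 equiv | a closed flask charged with all of it at once and left for 3.0 min | 3.0 min |
| west | 0.059 M (fed, over 2.40 min) | 1.20 equiv | all but starting material at the start; starting material goes in evenly over 2.40 min, the run ends at 3.0 min | 3.0 min |
| north | 0.059 M | 1.20 equiv (fed, over 2.40 min) | all but reagent at the start; reagent goes in evenly over 2.40 min, the run ends at 3.0 min | 3.0 min |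

- the stated concentrations are those of everything mixed, before any reaction; amounts are the same in each set-up
- the feed brings no volume worth counting
- run time (north-west): 3.0 min

- the set-up with the highest share of target in all that became target or side product, at the outlet or at the end ("none" if the first two lie within 2 percentage points) (south / north-west / west / north / none)
- share of target in all that became target or side product, at the outlet or at the end, south
- share of target in all that became target or side product, at the outlet or at the end, north-west
- share of target in all that became target or side product, at the outlet or at the end, west
- share of target in all that became target or side product, at the outlet or at the end, north

**Bench rule.** The first step makes intermediate and by-product, the second turns intermediate into target, and the third joins starting material and by-product into side product. At the bench I would call the reagent in excess, treat the first step as pseudo-first-order and ignore the third. In the north-west flask this gave a half-life of 0.549 min, so the run lasts 5.46 half-lives.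

**The border.** I then wrote the balance of the starting material in fractions of its charge. It leaves by two routes, and the third step's rate over the first's is the selectivity factor 0.502 times by-product over reagent. The routes draw equally when by-product over reagent reaches 1.99. Counting no side product, that happens once 0.799 of the charge has passed the first step, short of the whole charge, so by that point the third step can no longer be ignored and the bench rule has stopped working.

**Tank ceiling.** In the south tank this ratio holds at outlet values. Supposing no starting material and no intermediate at the outlet, and taking the factor as half, the squared terms cancel and the side product comes to 0.294 of the charge, a limiting case and not an estimate of this tank. The mean lifetime of intermediate, 2.42 min, is close to the residence time of 3.0 min, so in the south tank some intermediate reaches the outlet without having become target. I committed to a south share below 70.6%, and I went no further.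

**The forecast.** It chose north-west, giving south 64.6%, north-west 70.9%, west 67.7% and north 61.8%, on the ground that “the flask does best by reacting the starting material early while reagent is plentiful and by-product scarce”.

**The result.** The simulation put north-west first, with south 64.6%, north-west 71.2%, west 68.1% and north 61.8%.

    starting material + reagent → intermediate + by-product (k1 = 0.297 /M/s)
    intermediate → target (k2 = 0.00689 /s)
    starting material + by-product → side product (k3 = 0.149 /M/s)

**Two clocks.** In the north-west flask, with the other concentrations as charged, starting material has a half-life of 0.55 min by the first step, shorter than the 1.3 min of by-product by the third. Their ratio is the equivalents of reagent over the selectivity factor, 2.39. In the flow tank at ten times the residence time, the share of target stood at 69.8%, just under the tank ceiling of 70.6%.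

The constants are assumed.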